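**Plan**

1. Retrosynthesis (spiro[4.5]decane numbering: C1–C4 five-membered ring, C5 spiro carbon, C6–C10 six-membered ring): remove the C9 acetate, transpose the enone with loss of the C6 methyl (C6 carbonyl, C7=C8), and take the C1 ester back to a ketone.
2. Enabling feature: C5 then lies between the C1 and C6 carbonyls and C7 is the methyl of the C6 acetyl group, so C5–C6–C7 is a 1,3-dinucleophile.
3. One operation cuts C5–C10 (Michael) and C7–C8 (aldol condensation): (4S)-2-acetyl-4-isopropenylcyclopentanone plus (E)-crotonaldehyde as the C8–C9–C10 dielectrophile.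
4. Forward: the five-membered ring comes from (S)-limonene (ring cleavage, aldol reclosure, epoxidation, isomerisation to the 1,3-diketone); the six-membered ring is then spiro-annulated; redox and ester adjustments finish the route.
5. Stereochemistry: C3 from (S)-limonene; C10 from the (S)-diarylprolinol catalyst; C5 by attack anti to the C3 isopropenyl; C1 by hydride delivery anti to C10; C9 by acetoxylation anti to the C10 methyl.

Key step: step 6

Remark: centres that are destroyed later are carried as mixtures (oxirane carbons of 2 and 7, carbinol carbons of 3, 5 and 11, the acetyl-bearing carbon of 8, C6 of 14 and 15); (S)-(−)-limonene and (S)-α,α-diphenylprolinol trimethylsilyl ether are taken as commercial.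

**Step 1**
Reactants: 1 (S)-(−)-limonene
Product: 2 (4S)-1-methyl-4-(prop-1-en-2-yl)-7-oxabicyclo[4.1.0]heptane (limonene 1,2-oxide, cis/trans mixture)
Conditions: mCPBA (1.0 equiv), NaHCO3, CH2Cl2, 0 °C
Reagents that add atoms: mCPBA, O=C(OO)c1cccc(Cl)c1
Why: Prilezhaev epoxidation should take place only at the more electron-rich trisubstituted ring alkene and leave the 1,1-disubstituted isopropenyl group, and the oxirane configuration is irrelevant because both carbons become carbonyl groups in step 2.

**Step 2**
Reactants: 2 limonene 1,2-oxide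
Product: 4 (3S)-6-oxo-3-(prop-1-en-2-yl)heptanal, via limonene-1,2-diol 3 (not isolated)
Conditions: H5IO6 (1.1 equiv), THF/H2O, 0 °C → rt
Reagents that add atoms: water, O
Why: Acid-catalysed hydrolysis of the oxirane to the 1,2-diol followed in the same flask by Malaprade glycol cleavage should open the six-membered ring to the keto aldehyde without touching the stereocentre or the isopropenyl group.

**Step 3**
Reactants: 4 (3S)-6-oxo-3-(prop-1-en-2-yl)heptanal
Product: 6 1-[(4R)-4-(prop-1-en-2-yl)cyclopent-1-en-1-yl]ethan-1-one, via cyclopentane ketol 5 (not isolated)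
Conditions: 2% aq KOH, Et2O, rt
Reagents that add atoms: none
Why: Under aqueous hydroxide the internal ketone enolate should add to the more electrophilic aldehyde (intramolecular aldol condensation, 5-(enolexo)-exo-trig, then E1cB loss of water) to give the acetylcyclopentene, whereas amine–acid conditions are avoided because the enamine pathway leads to the regioisomeric cyclopentenecarbaldehyde.

**Step 4**
Reactants: 6 1-[(4R)-4-(prop-1-en-2-yl)cyclopent-1-en-1-yl]ethan-1-one
Product: 7 1-[(3R)-3-(prop-1-en-2-yl)-6-oxabicyclo[3.1.0]hexan-1-yl]ethan-1-one (oxirane diastereomers)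
Conditions: 30% H2O2, aq NaOH, MeOH, 0 °C
Reagents that add atoms: hydrogen peroxide, OO
Why: Weitz–Scheffer nucleophilic epoxidation should oxidise only the electron-poor enone alkene, and the face of attack does not matter because the oxirane is isomerised in step 5.

**Step 5**
Reactants: 7 epoxy ketone
Product: 8 (4S)-2-acetyl-4-(prop-1-en-2-yl)cyclopentan-1-one (enol/keto and epimer mixture at the acetyl-bearing carbon)
Conditions: Pd(PPh3)4 (5 mol%), Ph2PCH2CH2PPh2 (5 mol%), toluene, 100 °C
Reagents that add atoms: none
Why: Zerovalent palladium should insert into the Cα–O bond of the α,β-epoxy ketone to give a palladium enolate alkoxide that undergoes β-hydride elimination and reductive elimination (palladium-catalysed isomerisation of epoxy ketones to 1,3-diketones), which leaves the remote stereocentre and the isopropenyl group untouched.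

**Step 6**
Reactants: 8 (4S)-2-acetyl-4-(prop-1-en-2-yl)cyclopentan-1-one; 9 (E)-but-2-enal (crotonaldehyde, 1.5 equiv)
Product: 12 (3S,5S,10R)-10-methyl-3-(prop-1-en-2-yl)spiro[4.5]dec-7-ene-1,6-dione, via Michael adduct 10 (not isolated), via spiro ketol 11 (not isolated)
Conditions: (S)-α,α-diphenylprolinol trimethylsilyl ether (20 mol%), PhCO2H (20 mol%), toluene, 0 °C → rt; then p-TsOH·H2O (30 mol%), 40 °C, same flask
Reagents that add atoms: none
Why: The amine catalyst condenses with crotonaldehyde to an E-iminium ion, the enol of 8 adds through its central carbon to the β-carbon (C5–C10 bond), and after hydrolysis to 10 the acetyl group enolises and closes onto the aldehyde (C7–C8 bond) with loss of water. The closest known reaction type is the iminium-catalysed Michael addition of 1,3-dicarbonyl compounds to enals followed by intramolecular aldol condensation to cyclohexenones (organocatalytic Robinson-type [3+3] annulation). The six-membered ring closes in a 6-(enolendo)-exo-trig aldol mode and dehydration fixes the C7=C8 enone. C10 is set by the catalyst, whose diphenyl(silyloxy)methyl group shields one face of the iminium ion so that the nucleophile adds to the opposite face of the β-carbon, which should give the R configuration at the methyl-bearing carbon of 10. C5 is set by the substrate through attack of the planar enol on the face of the five-membered ring anti to the C3 isopropenyl group. The step needs C- over O-alkylation, secured by the soft iminium acceptor and the reversibility of oxa-Michael addition, and closure through the acetyl methyl and not the ring methylene, secured because only the former aldol can dehydrate to a conjugated enone whereas the bridged ketol from the ring methylene would need a bridgehead alkene and reverts.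

**Step 7**
Reactants: 12 spiro enedione
Product: 13 (1R,3S,5S,10R)-1-hydroxy-10-methyl-3-(prop-1-en-2-yl)spiro[4.5]dec-7-en-6-one
Conditions: NaBH4, MeOH/CH2Cl2 (1:1), −78 °C; aq NH4Cl
Reagents that add atoms: none
Why: At low temperature NaBH4 should reduce the saturated cyclopentanone faster than the conjugated enone, and hydride should approach C1 from the face flanked by the flat C6 carbonyl carbon and not from the face blocked by C10 and its methyl group, which places the new hydroxyl cis to C10 (1R).

**Step 8**
Reactants: 13 hydroxy enone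
Product: 14 (1R,3S,5S,10R)-6,10-dimethyl-3-(prop-1-en-2-yl)spiro[4.5]dec-7-ene-1,6-diol (C6 epimers)
Conditions: MeLi (3 equiv), THF, −78 → −20 °C; aq NH4Cl
Reagents that add atoms: methyllithium, [Li]C
Why: After deprotonation of the hydroxyl, methyllithium should add 1,2 to the enone carbonyl (hard nucleophile, no 1,4-addition), and the configuration of the new C6 carbinol is irrelevant because this centre becomes sp2 in step 10.

**Step 9**
Reactants: 14 diol
Product: 15 (1R,3S,5S,10R)-6-hydroxy-6,10-dimethyl-3-(prop-1-en-2-yl)spiro[4.5]dec-7-en-1-yl 2-methylpropanoate (C6 epimers)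
Conditions: (i-PrCO)2O (1.3 equiv), Et3N, DMAP (10 mol%), CH2Cl2, 0 °C → rt
Reagents that add atoms: isobutyric anhydride, CC(C)C(=O)OC(=O)C(C)C
Why: DMAP-catalysed acylation should esterify the secondary C1 hydroxyl and leave the far more hindered tertiary allylic C6 hydroxyl free.

**Step 10**
Reactants: 15 tertiary allylic alcohol
Product: 16 (1R,3S,5R,10R)-6,10-dimethyl-8-oxo-3-(prop-1-en-2-yl)spiro[4.5]dec-6-en-1-yl 2-methylpropanoate
Conditions: pyridinium chlorochromate [C5H5NH][CrO3Cl] (2.5 equiv), 4 Å MS, CH2Cl2, rt
Reagents that add atoms: pyridinium chlorochromate, [O-][Cr](=O)(=O)Cl.c1cc[nH+]cc1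
Why: In this Babler–Dauben oxidative transposition the tertiary allylic chromate ester should undergo a [3,3]-sigmatropic shift to the C8 chromate, which is oxidised to the ketone and gives the 6-methyl-6-en-8-one.

**Step 11**
Reactants: 16 spiro enone
Product: 17 (1R,3S,5R,9R,10S)-9-(acetyloxy)-6,10-dimethyl-8-oxo-3-(prop-1-en-2-yl)spiro[4.5]dec-6-en-1-yl 2-methylpropanoate (target)
Conditions: Mn(OAc)3·2H2O (3 equiv), benzene, reflux (Dean–Stark)
Reagents that add atoms: manganese triacetate, CC(=O)[O-].CC(=O)[O-].CC(=O)[O-].[Mn+3]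
Why: Mn(OAc)3 α'-acetoxylation of the enone should proceed through the manganese enolate at C9, the only enolisable α'-position, with acetate delivered anti to the adjacent C10 methyl group to give the trans (9R) acetate, which should also be the more stable diequatorial epimer.

**Compound list**

1 | (S)-(−)-limonene, (4S)-1-methyl-4-(prop-1-en-2-yl)cyclohex-1-ene | C=C(C)[C@@H]1CC=C(C)CC1 | starting material
2 | (4S)-1-methyl-4-(prop-1-en-2-yl)-7-oxabicyclo[4.1.0]heptane, cis/trans mixture | C=C(C)[C@@H]1CC2OC2(C)CC1 | intermediate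
3 | (4S)-1-methyl-4-(prop-1-en-2-yl)cyclohexane-1,2-diol | C=C(C)[C@@H]1CC(O)C(C)(O)CC1 | intermediate
4 | (3S)-6-oxo-3-(prop-1-en-2-yl)heptanal | C=C(C)[C@H](CC=O)CCC(C)=O | intermediate
5 | 1-[(4S)-2-hydroxy-4-(prop-1-en-2-yl)cyclopentyl]ethan-1-one | C=C(C)[C@@H]1CC(O)C(C(C)=O)C1 | intermediate
6 | 1-[(4R)-4-(prop-1-en-2-yl)cyclopent-1-en-1-yl]ethan-1-one | C=C(C)[C@@H]1CC=C(C(C)=O)C1 | intermediate
7 | 1-[(3R)-3-(prop-1-en-2-yl)-6-oxabicyclo[3.1.0]hexan-1-yl]ethan-1-one | C=C(C)[C@@H]1CC2OC2(C(C)=O)C1 | intermediate
8 | (4S)-2-acetyl-4-(prop-1-en-2-yl)cyclopentan-1-one | C=C(C)[C@@H]1CC(=O)C(C(C)=O)C1 | intermediate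
9 | (E)-but-2-enal | C/C=C/C=O | starting material
10 | (3R)-3-[(1R,4S)-1-acetyl-2-oxo-4-(prop-1-en-2-yl)cyclopentyl]butanal | C=C(C)[C@@H]1CC(=O)[C@@](C1)(C(C)=O)[C@H](C)CC=O | intermediate
11 | (3S,5S,10R)-8-hydroxy-10-methyl-3-(prop-1-en-2-yl)spiro[4.5]decane-1,6-dione | C=C(C)[C@@H]1CC(=O)[C@@]2(C1)C(=O)CC(O)C[C@H]2C | intermediate
12 | (3S,5S,10R)-10-methyl-3-(prop-1-en-2-yl)spiro[4.5]dec-7-ene-1,6-dione | C=C(C)[C@@H]1CC(=O)[C@@]2(C1)C(=O)C=CC[C@H]2C | intermediate
13 | (1R,3S,5S,10R)-1-hydroxy-10-methyl-3-(prop-1-en-2-yl)spiro[4.5]dec-7-en-6-one | C=C(C)[C@@H]1C[C@@H](O)[C@@]2(C1)C(=O)C=CC[C@H]2C | intermediate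
14 | (1R,3S,5S,10R)-6,10-dimethyl-3-(prop-1-en-2-yl)spiro[4.5]dec-7-ene-1,6-diol | C=C(C)[C@@H]1C[C@@H](O)[C@@]2(C1)C(C)(O)C=CC[C@H]2C | intermediate
15 | (1R,3S,5S,10R)-6-hydroxy-6,10-dimethyl-3-(prop-1-en-2-yl)spiro[4.5]dec-7-en-1-yl 2-methylpropanoate | C=C(C)[C@@H]1C[C@@H](OC(=O)C(C)C)[C@@]2(C1)C(C)(O)C=CC[C@H]2C | intermediate
16 | (1R,3S,5R,10R)-6,10-dimethyl-8-oxo-3-(prop-1-en-2-yl)spiro[4.5]dec-6-en-1-yl 2-methylpropanoate | C=C(C)[C@@H]1C[C@@H](OC(=O)C(C)C)[C@@]2(C1)C(C)=CC(=O)C[C@H]2C | intermediate
17 | (1R,3S,5R,9R,10S)-9-(acetyloxy)-6,10-dimethyl-8-oxo-3-(prop-1-en-2-yl)spiro[4.5]dec-6-en-1-yl 2-methylpropanoate | C=C(C)[C@@H]1C[C@@H](OC(=O)C(C)C)[C@@]2(C1)C(C)=CC(=O)[C@H](OC(C)=O)[C@H]2C | target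

**Totals**

Total step count: 11. Longest linear sequence: 11 steps (1 → 17); crotonaldehyde 9 enters as a commercial fragment.

**Steps most likely to fail**

Step 6. The facial selectivity at C5 rests on remote induction by the C3 isopropenyl group and may be poor or opposed by the catalyst, and crotonaldehyde self-condensation may consume the acceptor. The fallback sets out from 8 and uses catalyst control for both centres. Iridium-catalysed branched-selective allylic alkylation of the enolate of 8 with (E)-but-2-en-1-yl methyl carbonate ([Ir(cod)Cl]2, BINOL-derived bis(1-phenylethyl)amine phosphoramidite of the enantiomeric series that delivers the R allylic carbon, LiOt-Bu, THF) should give (2R,4S)-2-acetyl-2-[(2R)-but-3-en-2-yl]-4-(prop-1-en-2-yl)cyclopentan-1-one F1. Aldehyde-selective Wacker oxidation of the monosubstituted vinyl group (PdCl2(PhCN)2, CuCl2, AgNO2, O2, t-BuOH/MeNO2; the isopropenyl group is inert) should then give aldehyde 10. The fallback returns to the route at 10, which is closed to 12 with p-TsOH·H2O as in the second stage of step 6.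

Step 7. Hydride may be delivered to the wrong face of the C1 carbonyl, or the enone carbonyl may be reduced in competition. The fallback sets out from 12 and corrects the carbinol centre by inversion. If reduction gives mainly the epimer (1S,3S,5S,10R)-1-hydroxy-10-methyl-3-(prop-1-en-2-yl)spiro[4.5]dec-7-en-6-one F2, Mitsunobu reaction with 4-nitrobenzoic acid (PPh3, diisopropyl azodicarboxylate, THF) should give with inversion (1R,3S,5S,10R)-10-methyl-6-oxo-3-(prop-1-en-2-yl)spiro[4.5]dec-7-en-1-yl 4-nitrobenzoate F3. Methanolysis (K2CO3, MeOH, 0 °C) returns to the route at 13.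

Step 11. Acetate may be delivered cis to the C10 methyl, oxidation may occur at the allylic C6 methyl, or radical addition to the isopropenyl group may intervene. The fallback sets out from 16 and separates enolate formation from oxygen transfer. Kinetic deprotonation at C9 (LiN(SiMe3)2, THF, −78 °C) and hydroxylation of the lithium enolate with 2-(phenylsulfonyl)-3-phenyloxaziridine anti to the C10 methyl should give (1R,3S,5R,9R,10S)-9-hydroxy-6,10-dimethyl-8-oxo-3-(prop-1-en-2-yl)spiro[4.5]dec-6-en-1-yl 2-methylpropanoate F4. Acetylation (Ac2O, pyridine, DMAP) returns to the route at 17; any cis acetate could be equilibrated to the trans epimer with a mild base.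

**Further compounds**

F1 | step 6 | (2R,4S)-2-acetyl-2-[(2R)-but-3-en-2-yl]-4-(prop-1-en-2-yl)cyclopentan-1-one | C=C(C)[C@@H]1CC(=O)[C@@](C1)(C(C)=O)[C@H](C)C=C
F2 | step 7 | (1S,3S,5S,10R)-1-hydroxy-10-methyl-3-(prop-1-en-2-yl)spiro[4.5]dec-7-en-6-one | C=C(C)[C@@H]1C[C@H](O)[C@@]2(C1)C(=O)C=CC[C@H]2C
F3 | step 7 | (1R,3S,5S,10R)-10-methyl-6-oxo-3-(prop-1-en-2-yl)spiro[4.5]dec-7-en-1-yl 4-nitrobenzoate | C=C(C)[C@@H]1C[C@@H](OC(=O)c3ccc(cc3)[N+](=O)[O-])[C@@]2(C1)C(=O)C=CC[C@H]2C
F4 | step 11 | (1R,3S,5R,9R,10S)-9-hydroxy-6,10-dimethyl-8-oxo-3-(prop-1-en-2-yl)spiro[4.5]dec-6-en-1-yl 2-methylpropanoate | C=C(C)[C@@H]1C[C@@H](OC(=O)C(C)C)[C@@]2(C1)C(C)=CC(=O)[C@H](O)[C@H]2C
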